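**Strategy.** The dihydropyran ring is cut across its CH2–CH(OH) bond and its enol-ether O–C10 bond, a [3+3] union. The feature exploited is that C10 of the dibenzo[b,f]oxepine is a masked ketone carbon and the pyran CH2 hangs on C11, so C10/C11/CH2 is a ketone homoenolate. In one flask a 1-methoxyallyllithium (from the 11-stannylmethyl-10-methoxy oxepine) is acylated at CH2 by a lactic-acid-derived dioxolanone that carries the quaternary stereocentre. Acid then expels pivaldehyde, and the freed tertiary hydroxyl displaces methanol at C10. The resulting pyran-3-one is reduced under reagent control to the (S)-carbinol.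

Key step: step 11

Step 1
Reactants: 1 2-(2-bromo-4-methoxyphenyl)acetic acid; 2 3-methoxyphenol
Product: 3 2-[4-methoxy-2-(3-methoxyphenoxy)phenyl]acetic acid
Conditions: CuI (10 mol%), N,N-dimethylglycine (30 mol%), Cs2CO3 (3 equiv), dioxane, 100 °C; aq. HCl work-up
Reagents that add atoms: none
Why: Ullmann diaryl ether synthesis, in which the aryl bromide couples with the phenoxide while the acid is carried as its carboxylate.

Step 2
Reactants: 3 2-[4-methoxy-2-(3-methoxyphenoxy)phenyl]acetic acid
Product: 4 3,7-dimethoxydibenzo[b,f]oxepin-10(11H)-one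
Conditions: P2O5 in MeSO3H (1:10 w/w), 50 °C
Reagents that add atoms: none
Why: Intramolecular Friedel–Crafts acylation should close the seven-membered ketone at the phenoxy-ring carbon that is ortho to the ether oxygen and para to OMe, the only activated site within reach.

Step 3
Reactants: 4 3,7-dimethoxydibenzo[b,f]oxepin-10(11H)-one
Product: 5 3,7-dihydroxydibenzo[b,f]oxepin-10(11H)-one
Conditions: BBr3 (4 equiv), CH2Cl2, −78 °C → rt; aq. work-up
Reagents that add atoms: none
Why: Lewis-acid-assisted SN2 cleavage of both aryl methyl ethers, done before any acid-sensitive alkene is present; the diaryl ether and ketone should survive.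

Step 4
Reactants: 5 3,7-dihydroxydibenzo[b,f]oxepin-10(11H)-one
Product: 6 2-bromo-3,7-dihydroxydibenzo[b,f]oxepin-10(11H)-one
Conditions: NBS (1.0 equiv), MeCN, −30 → 0 °C
Reagents that add atoms: N-bromosuccinimide O=C1CCC(=O)N1Br
Why: Electrophilic aromatic bromination should go to ring A (ring B is deactivated by the para carbonyl), at C2, which is ortho to the hydroxyl and para to the ether oxygen, whereas C4 is flanked by two oxygens.

Step 5
Reactants: 6 2-bromo-3,7-dihydroxydibenzo[b,f]oxepin-10(11H)-one
Product: 7 2-bromo-3,7-bis(triisopropylsilyloxy)dibenzo[b,f]oxepin-10(11H)-one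
Conditions: iPr3SiCl (2.5 equiv), imidazole (5 equiv), DMF, 40 °C
Reagents that add atoms: chlorotriisopropylsilane CC(C)[Si](Cl)(C(C)C)C(C)C
Why: Standard phenol silylation; the TIPS ethers should survive amide bases, MeLi at −78 °C and mild acid, and fall to fluoride at the end.

Step 6
Reactants: 7 2-bromo-3,7-bis(triisopropylsilyloxy)dibenzo[b,f]oxepin-10(11H)-one
Product: 8 2-(3-methylbut-2-enyl)-3,7-bis(triisopropylsilyloxy)dibenzo[b,f]oxepin-10(11H)-one
Conditions: tributyl(3-methylbut-2-enyl)stannane (1.5 equiv), Pd(PPh3)4 (5 mol%), DMF, 90 °C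
Reagents that add atoms: tributyl(3-methylbut-2-enyl)stannane CC(C)=CC[Sn](CCCC)(CCCC)CCCC
Why: Stille coupling should install the linear prenyl group under neutral conditions that tolerate the enolisable ketone and the silyl ethers.

Step 7
Reactants: 8 2-(3-methylbut-2-enyl)-3,7-bis(triisopropylsilyloxy)dibenzo[b,f]oxepin-10(11H)-one
Product: 9 2-(3-methylbut-2-enyl)-11-[(tributylstannyl)methyl]-3,7-bis(triisopropylsilyloxy)dibenzo[b,f]oxepin-10(11H)-one (racemic at C11)
Conditions: KN(SiMe3)2 (1.05 equiv), THF, −78 °C; Bu3SnCH2I (1.2 equiv), −78 → 0 °C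
Reagents that add atoms: tributyl(iodomethyl)stannane CCCC[Sn](CI)(CCCC)CCCC
Why: Enolate alkylation, in which the C11 methylene (benzylic and alpha to the ketone) forms a soft enolate that the primary iodide should C-alkylate once; this brings in the future pyran CH2.

Step 8
Reactants: 9 2-(3-methylbut-2-enyl)-11-[(tributylstannyl)methyl]-3,7-bis(triisopropylsilyloxy)dibenzo[b,f]oxepin-10(11H)-one
Product: 10 10-methoxy-2-(3-methylbut-2-enyl)-11-[(tributylstannyl)methyl]-3,7-bis(triisopropylsilyloxy)dibenzo[b,f]oxepine
Conditions: KN(SiMe3)2 (1.2 equiv), THF/DMPU, −78 °C; Me2SO4 (1.5 equiv), −78 → 0 °C; Et3N quench, chromatography on basic alumina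
Reagents that add atoms: dimethyl sulfate COS(=O)(=O)OC
Why: O-methylation of the fully substituted potassium enolate by a hard electrophile in a dipolar medium (C-methylation would build a quaternary carbon) masks the C10 carbonyl as an enol ether and makes the CH2SnBu3 group allylic.

Step 9
Reactants: 11 (R)-lactic acid; 12 pivaldehyde
Product: 13 (2R,5R)-2-tert-butyl-5-methyl-1,3-dioxolan-4-one (cis)
Conditions: TsOH·H2O (cat.), H2SO4 (cat.), pentane, reflux with water separator; crystallisation of the cis acetal from pentane/Et2O at −78 °C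
Reagents that add atoms: none
Why: Acid-catalysed acetalisation, in which the cis acetal is purified by crystallisation so that the acetal carbon can relay the lactate configuration (self-regeneration of stereocentres).

Step 10
Reactants: 13 (2R,5R)-2-tert-butyl-5-methyl-1,3-dioxolan-4-one; 14 5-iodo-2-methylpent-2-ene
Product: 15 (2R,5S)-2-tert-butyl-5-methyl-5-(4-methylpent-3-enyl)-1,3-dioxolan-4-one
Conditions: LiN(iPr)2 (1.1 equiv), THF, −78 °C; 14 (1.5 equiv), DMPU, −78 → −30 °C
Reagents that add atoms: none
Why: Enolate alkylation anti to the tert-butyl group should replace H by the homoprenyl chain with retention, setting the quaternary centre that becomes (S) in the target.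

Step 11
Reactants: 10 10-methoxy-2-(3-methylbut-2-enyl)-11-[(tributylstannyl)methyl]-3,7-bis(triisopropylsilyloxy)dibenzo[b,f]oxepine; 15 (2R,5S)-2-tert-butyl-5-methyl-5-(4-methylpent-3-enyl)-1,3-dioxolan-4-one
Product: 19 (S)-2-methyl-2-(4-methylpent-3-enyl)-2H-pyran-3(4H)-one fused through its O–C=C edge to C10–C11 of the 2-prenyl-3,7-bis(triisopropylsilyloxy)dibenzo[b,f]oxepine, via allyllithium 16 (not isolated), via lithium lactolate 17 (not isolated), via hydroxy ketone 18 (not isolated)
Conditions: (i) MeLi (1.05 equiv), THF, −78 °C; (ii) transfer into 15 (1.5 equiv), THF, −78 °C; (iii) CSA (3 equiv), CH2Cl2, 5 Å MS, −78 → 40 °C, all in one flask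
Reagents that add atoms: none
Why: Sn–Li exchange should give the 1-methoxyallyllithium 16, a homoenolate equivalent of the oxepinone whose oxygen-bearing terminus C10 is tertiary and diaryl-flanked, so the hindered lactone carbonyl of 15 is attacked only through the primary CH2 terminus and the addition stops at lactolate 17 at −78 °C (as in lactol formation from lactones and organolithiums). Acid then collapses 17 with loss of pivaldehyde to hydroxy ketone 18 and protonates the enol ether at C11 to the C10 oxocarbenium ion, which the tertiary hydroxyl captures in a 6-exo-trig closure; loss of methanol and of the C11 proton restores the C10=C11 bond. The closest known reaction types are gamma-acylation of metalated allyl ethers, ketone synthesis from lactones and acid-catalysed alcohol addition to an enol ether (the chemistry of tetrahydropyranyl ether formation). No new stereocentre is formed, and the quaternary centre comes unchanged from 15 because it has no alpha hydrogen. The step needs gamma- over alpha-acylation (secured by the blocked C10 terminus) and six-ring O-closure over furan formation (secured because the new carbon is a ketone without a hydroxyl, and the alcohol outcompetes the carbonyl oxygen for the oxocarbenium ion under anhydrous conditions).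

Step 12
Reactants: 19 (S)-pyran-3-one fused to the bis(triisopropylsilyloxy) oxepine
Product: 20 (2S,3S)-2-methyl-2-(4-methylpent-3-enyl)-3,4-dihydro-2H-pyran-3-ol fused to the 2-prenyl-3,7-bis(triisopropylsilyloxy)dibenzo[b,f]oxepine
Conditions: (R)-Me-CBS oxazaborolidine (0.2 equiv), catecholborane (1.8 equiv), PhMe, −78 → −40 °C; MeOH, then aq. NaHCO3
Reagents that add atoms: none
Why: Corey–Bakshi–Shibata reduction, in which the ketone is flanked by a quaternary carbon (large) and a CH2 (small), so the (R)-catalyst should deliver hydride to the face giving the (S)-carbinol (OH trans to the ring methyl) by reagent control, while catecholborane at low temperature leaves the trisubstituted alkenes alone.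

Step 13
Reactants: 20 bis(triisopropylsilyl) ether of the target
Product: 21 CNP0185870.1
Conditions: Bu4NF (2.5 equiv), AcOH (2.5 equiv), THF, 0 °C
Reagents that add atoms: none
Why: Buffered fluoride desilylation should free both phenols without touching the enol ether, the alkenes or the carbinol.

**Compound list**

1 | 2-(2-bromo-4-methoxyphenyl)acetic acid | COc1ccc(CC(=O)O)c(Br)c1 | starting material
2 | 3-methoxyphenol | COc1cccc(O)c1 | starting material
3 | 2-[4-methoxy-2-(3-methoxyphenoxy)phenyl]acetic acid | COc1cccc(Oc2cc(OC)ccc2CC(=O)O)c1 | intermediate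
4 | 3,7-dimethoxydibenzo[b,f]oxepin-10(11H)-one | O=C1Cc2ccc(OC)cc2Oc2cc(OC)ccc12 | intermediate
5 | 3,7-dihydroxydibenzo[b,f]oxepin-10(11H)-one | O=C1Cc2ccc(O)cc2Oc2cc(O)ccc12 | intermediate
6 | 2-bromo-3,7-dihydroxydibenzo[b,f]oxepin-10(11H)-one | O=C1Cc2cc(Br)c(O)cc2Oc2cc(O)ccc12 | intermediate
7 | 2-bromo-3,7-bis(triisopropylsilyloxy)dibenzo[b,f]oxepin-10(11H)-one | O=C1Cc2cc(Br)c(O[Si](C(C)C)(C(C)C)C(C)C)cc2Oc2cc(O[Si](C(C)C)(C(C)C)C(C)C)ccc12 | intermediate
8 | 2-(3-methylbut-2-enyl)-3,7-bis(triisopropylsilyloxy)dibenzo[b,f]oxepin-10(11H)-one | O=C1Cc2cc(CC=C(C)C)c(O[Si](C(C)C)(C(C)C)C(C)C)cc2Oc2cc(O[Si](C(C)C)(C(C)C)C(C)C)ccc12 | intermediate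
9 | 2-(3-methylbut-2-enyl)-11-[(tributylstannyl)methyl]-3,7-bis(triisopropylsilyloxy)dibenzo[b,f]oxepin-10(11H)-one, racemic at C11 | O=C1C(C[Sn](CCCC)(CCCC)CCCC)c2cc(CC=C(C)C)c(O[Si](C(C)C)(C(C)C)C(C)C)cc2Oc2cc(O[Si](C(C)C)(C(C)C)C(C)C)ccc12 | intermediate
10 | 10-methoxy-2-(3-methylbut-2-enyl)-11-[(tributylstannyl)methyl]-3,7-bis(triisopropylsilyloxy)dibenzo[b,f]oxepine | COC1=C(C[Sn](CCCC)(CCCC)CCCC)c2cc(CC=C(C)C)c(O[Si](C(C)C)(C(C)C)C(C)C)cc2Oc2cc(O[Si](C(C)C)(C(C)C)C(C)C)ccc12 | intermediate
11 | (R)-lactic acid | C[C@@H](O)C(=O)O | starting material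
12 | pivaldehyde | CC(C)(C)C=O | starting material
13 | (2R,5R)-2-tert-butyl-5-methyl-1,3-dioxolan-4-one (tert-butyl cis to methyl) | C[C@H]1O[C@@H](C(C)(C)C)OC1=O | intermediate
14 | 5-iodo-2-methylpent-2-ene | CC(C)=CCCI | starting material
15 | (2R,5S)-2-tert-butyl-5-methyl-5-(4-methylpent-3-enyl)-1,3-dioxolan-4-one (tert-butyl cis to methyl) | CC(C)=CCC[C@]1(C)O[C@@H](C(C)(C)C)OC1=O | intermediate
16 | [10-methoxy-2-(3-methylbut-2-enyl)-3,7-bis(triisopropylsilyloxy)dibenzo[b,f]oxepin-11-yl]methyllithium (1-methoxyallyllithium) | COC1=C(C[Li])c2cc(CC=C(C)C)c(O[Si](C(C)C)(C(C)C)C(C)C)cc2Oc2cc(O[Si](C(C)C)(C(C)C)C(C)C)ccc12 | intermediate (not isolated)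
17 | lithium (2R,5S)-2-tert-butyl-5-methyl-5-(4-methylpent-3-enyl)-4-(oxepin-11-ylmethyl)-1,3-dioxolan-4-olate, oxepine substituted as in 16, configuration at C4 undefined | CC(C)=CCC[C@]1(C)O[C@@H](C(C)(C)C)OC1(O[Li])CC1=C(OC)c2ccc(O[Si](C(C)C)(C(C)C)C(C)C)cc2Oc2cc(O[Si](C(C)C)(C(C)C)C(C)C)c(CC=C(C)C)cc12 | intermediate (not isolated)
18 | (S)-3-hydroxy-3,7-dimethyl-1-[10-methoxy-2-(3-methylbut-2-enyl)-3,7-bis(triisopropylsilyloxy)dibenzo[b,f]oxepin-11-yl]oct-6-en-2-one | COC1=C(CC(=O)[C@@](C)(O)CCC=C(C)C)c2cc(CC=C(C)C)c(O[Si](C(C)C)(C(C)C)C(C)C)cc2Oc2cc(O[Si](C(C)C)(C(C)C)C(C)C)ccc12 | intermediate (not isolated)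
19 | (S)-2-methyl-2-(4-methylpent-3-enyl)-2H-pyran-3(4H)-one fused to C10–C11 of 2-prenyl-3,7-bis(triisopropylsilyloxy)dibenzo[b,f]oxepine (ring O on C10, ring CH2 on C11) | CC(C)=CCC[C@]1(C)OC2=C(CC1=O)c1cc(CC=C(C)C)c(O[Si](C(C)C)(C(C)C)C(C)C)cc1Oc1cc(O[Si](C(C)C)(C(C)C)C(C)C)ccc12 | intermediate
20 | (2S,3S)-alcohol from 19: quaternary carbon (S), carbinol (S), OH trans to the ring methyl; bis(triisopropylsilyl) ether of the target | CC(C)=CCC[C@]1(C)OC2=C(C[C@@H]1O)c1cc(CC=C(C)C)c(O[Si](C(C)C)(C(C)C)C(C)C)cc1Oc1cc(O[Si](C(C)C)(C(C)C)C(C)C)ccc12 | intermediate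
21 | CNP0185870.1: (2S,3S)-3-hydroxy-2-methyl-2-(4-methylpent-3-enyl)-3,4-dihydro-2H-pyran fused to C10–C11 of 2-prenyldibenzo[b,f]oxepine-3,7-diol | CC(C)=CCC[C@]1(C)OC2=C(C[C@@H]1O)c1cc(CC=C(C)C)c(O)cc1Oc1cc(O)ccc12 | target

**Totals.** Total step count: 13. Longest linear sequence: 11 (steps 1–8, then 11–13).

**Steps most likely to fail**

Step 11. In the anionic stage the lactolate may collapse early, so that the released ketone and pivaldehyde quench unreacted allyllithium, or the allyllithium may attack through its oxygen-bearing terminus. In the acid stage the methyl enol ether may hydrolyse to the 1,4-diketone and divert to Paal–Knorr furan closure. The fallback uncouples the two bond formations. It sets out from 15, which MeNHOMe·HCl/iPrMgCl should convert, with loss of pivaldehyde, into the Weinreb amide F1. The hydroxyl of F1 is deprotonated with iPrMgCl and allyllithium 16 (made from 10 as before) is added. The chelated adduct should survive until neutral work-up and give isolable hydroxy ketone 18. This is closed in a separate, independently tunable operation with anhydrous CSA and 5 Å MS, which returns to the route at 19.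

Step 12. Facial selectivity of hydride delivery may be poor because the ring oxygen next to the carbonyl perturbs catalyst binding, or the ketone may enolise toward the conjugated dienol. The fallback gives up reagent control. It sets out from 19 with an unselective Luche reduction (NaBH4, CeCl3·7H2O, MeOH, −78 °C). The two carbinol epimers are diastereomers, since the quaternary centre is fixed, and are separated by chromatography. The unwanted (R)-carbinol F2 is returned to 19 by Dess–Martin oxidation and recycled, and the wanted epimer rejoins the route at 20.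

Step 10. Alkylation of the thermally fragile dioxolanone enolate by an unactivated homoallylic iodide may be slow, letting enolate fragmentation or elimination of the iodide take over. The fallback builds the quaternary carbinol as a racemate and resolves it. It sets out from ethyl pyruvate and 4-methylpent-3-enylmagnesium bromide (from the commercial bromide), which should add at the ketone carbonyl at −78 °C to give the racemic ester F3. Saponification (LiOH) gives the racemic acid F4. Classical resolution through the salt with one enantiomer of 1-phenylethylamine gives the (S)-acid F5. Acetalisation with pivaldehyde (TsOH, pentane, water separator) returns to 15, accompanied by its acetal epimer F6, which serves equally in step 11 because the acetal carbon is expelled there.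

Further compounds
F1 | step 11 | (S)-2-hydroxy-N-methoxy-N,2,6-trimethylhept-5-enamide | CC(C)=CCC[C@](C)(O)C(=O)N(C)OC
F2 | step 12 | (2S,3R)-epimer of 20 (carbinol R, OH cis to the ring methyl) | CC(C)=CCC[C@]1(C)OC2=C(C[C@H]1O)c1cc(CC=C(C)C)c(O[Si](C(C)C)(C(C)C)C(C)C)cc1Oc1cc(O[Si](C(C)C)(C(C)C)C(C)C)ccc12
F3 | step 10 | ethyl 2-hydroxy-2,6-dimethylhept-5-enoate (racemic) | CCOC(=O)C(C)(O)CCC=C(C)C
F4 | step 10 | 2-hydroxy-2,6-dimethylhept-5-enoic acid (racemic) | CC(C)=CCCC(C)(O)C(=O)O
F5 | step 10 | (S)-2-hydroxy-2,6-dimethylhept-5-enoic acid | CC(C)=CCC[C@](C)(O)C(=O)O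
F6 | step 10 | (2S,5S)-2-tert-butyl-5-methyl-5-(4-methylpent-3-enyl)-1,3-dioxolan-4-one | CC(C)=CCC[C@]1(C)O[C@H](C(C)(C)C)OC1=O
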